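The numbers in the tables are simulated for substances that don't exist; the scatter is artificial.

Time can be struck out of this racemate before any flask is reckoned, and logarithms do it: by the steps under discussion the left-handed and the right-handed substrate meet the same c(reagent) and the same c(catalyst) at every moment, so these factors cancel from the ratio of the two rates. At a given temperature, the logarithm of the fraction of left-handed substrate left over the logarithm of the fraction of right-handed substrate left then stays constant, however the reagent fares on the way. Each substrate is half of the charge, so its fraction left is one minus twice its product reading.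

| setting | red | grey | violet | elm | cedar | ash | maple |
|---|---|---|---|---|---|---|---|
| left-handed substrate | 0.50 M | 0.50 M | 0.75 M | 0.50 M | 0.50 M | 0.50 M | 0.50 M |
| right-handed substrate | 0.50 M | 0.50 M | 0.75 M | 0.50 M | 0.50 M | 0.50 M | 0.50 M |
| reagent | 2 equiv | 2 equiv | 2 equiv | 2.00 equiv | 2.00 equiv | 2.00 equiv | 2.00 equiv |
| catalyst | 1 mol% | 1.5 mol% | 2 mol% | 2 mol% | 2 mol% | 2 mol% | 2 mol% |
| temperature | 20 °C | 53 °C | 20 °C | 45 °C | 5 °C | 25 °C | 65 °C |
| remark | run made earlier | run made earlier | run made earlier |  |  |  |  |
| time |  |  |  | 5.0 h | 5.0 h | 5.0 h | 5.0 h |

| run | time / h | left-handed product / % | right-handed product / % |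
|---|---|---|---|
| red | 3.00 | 21 | 16 |
| red | 5.00 | 28 | 22 |
| red | 8.00 | 36 | 27 |
| red | 10.0 | 36 | 27 |
| red | 15.0 | 42 | 32 |
| grey | 0.833 | 40 | 31 |
| grey | 1.50 | 42 | 38 |
| grey | 2.50 | 50 | 43 |
| grey | 3.00 | 44 | 42 |
| grey | 4.00 | 50 | 46 |
| grey | 5.00 | 47 | 45 |
| violet | 1.33 | 31 | 22 |
| violet | 3.00 | 43 | 31 |
| violet | 5.00 | 47 | 37 |
| violet | 8.00 | 48 | 40 |
| violet | 15.0 | 50 | 45 |

(each reading ± 1.5 percentage points)

- catalyst is single-handed; left-handed substrate and right-handed substrate are mirror images of each other, charged as a racemate, each of them at the stated concentration
- the numbers in the tables scatter with a standard deviation of 1.5 percentage points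
- steps under discussion: reagent + catalyst + right-handed substrate -> catalyst + right-handed product; reagent + catalyst + left-handed substrate -> catalyst + left-handed product; reagent <-> dormant form
- an excess is the difference of the two amounts in percent of their sum
- an excess is below zero if the other one leads

* the flask with the highest excess of left-handed product over right-handed product ("all alike" if they lie within 1.5 percentage points) (elm / cedar / ash / maple / all alike)
* excess of left-handed product over right-handed product at the end, elm
* excess of left-handed product over right-handed product at the end, cedar
* excess of left-handed product over right-handed product at the end, ash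
* excess of left-handed product over right-handed product at the end, maple

The last red reading gives 1.79 for this ratio but the first gives 1.41, so a single pair can't be trusted. A scatter of 1.5 percentage points also weighs heavily once little substrate stands, as in violet at 5.00 h, where the reading leaves 6.00 % of the left-handed substrate. Summing the logarithms over the red readings and the first two violet ones therefore gives the selectivity factor s = 1.71 at 20 °C.

But the flasks asked about stand at other temperatures. The first two grey readings, summed likewise, give 1.44 at 53 °C, a lower value. Taking ln s as straight in temperature gives 1.84 for cedar and, by extrapolation, 1.35 for maple, a larger factor for cedar, but this doesn't rank the two flasks, because the excess depends on conversion as well as on s.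

The factor s doesn't tell how far cedar gets. From red to grey, the logarithm per unit of time and catalyst grows by 7.84, and scaling red by this leaves 52.5 % of cedar's left-handed substrate. That scaling ignores the fall of c(reagent), so this is the weak number, but s then gives an excess of 23.4 % for cedar. Grey, cooler than maple and with less catalyst, already reads 47 % and 45 % at 5.00 h, an excess of 2.17 %, so maple is expected to be far converted with a small excess, and conversion together with s makes cedar the flask to back.

The forecast names cedar, with 4 % for elm, 23 % for cedar, 13 % for ash and 4 % for maple, expecting “a slight fall in selectivity on warming”.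

Cedar leads with 24.2 %, against 4.47 % for elm, 11.9 % for ash and 1.59 % for maple, so the forecast held. At 5.00 h cedar holds dormant form at 0.349 M and reagent at 26 % of its charge, yet s, carried from 1.71 to 1.84, turns its 52 % of left-handed substrate left into 23.2 %.

    reagent + catalyst + right-handed substrate → catalyst + right-handed product (k = 18.0 /M²/h, Ea = 48.0 kJ/mol)
    reagent + catalyst + left-handed substrate → catalyst + left-handed product (k = 34.0 /M²/h, Ea = 44.0 kJ/mol)
    reagent ⇌ dormant form (K = 1.20, k = 0.840 /h, Ea = 81.0 kJ/mol, ΔH = −26.0 kJ/mol)
    (constants at 5 °C)

The neighbour of maple with 0.500 equiv of reagent ends with reagent at 0 % and 71 % of its left-handed substrate left, which s = 1.35 turns into an excess of 12.8 %. The computed flask gives 14.1 %.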